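**Retrosynthetic overview**
- The target comes from its ring C benzyl ether, which arises by reductive opening of one furan ring of a (+)-pinoresinol mono-ether through the p-quinone methide of the free-phenol ring (the pinoresinol reductase step done with borohydride). Only the free-phenol side can open, which places the glycerol ether on ring A.
- The threo-(7''S,8''S) side chain comes from an Evans syn-aldol of the pinoresinol O-acetyl imide with O-benzylvanillin, followed by reductive auxiliary removal.
- (+)-Pinoresinol comes from a twofold oxidative quinone-methide cyclisation (DDQ) of (−)-secoisolariciresinol: the biosynthetic ring closures, reached from the reduced side.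
- (−)-Secoisolariciresinol comes from an auxiliary-controlled oxidative 8–8' enolate dimerisation of a dihydroferulic acid imide.
- Ring order: tetrahydrofuran 1 (C7–O–C9'), then tetrahydrofuran 2 (C7'–O–C9) in the same flask; ring 2 alone is re-opened later.

Assumption: the target is read as the threo-(7''S,8''S)-guaiacylglycerol 8''-O-4 ether of 9 (7S,8R,8'R; ring A = aryl on the tetrahydrofuran, ring B = benzylic aryl, ring C = glycerol aryl); dihydroferulic acid, both oxazolidinone reagents and O-benzylvanillin are bought.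

**Step 1**
Reactants: 1 3-(4-hydroxy-3-methoxyphenyl)propanoic acid (dihydroferulic acid); 2 (S)-4-isopropyloxazolidin-2-one
Product: 4 (S)-4-isopropyl-3-[3-(3-methoxy-4-pivaloyloxyphenyl)propanoyl]oxazolidin-2-one, via mixed pivalic anhydride 3 (not isolated)
Conditions: PivCl (2.1 equiv), Et3N (3.2 equiv), THF, −20 → 0 °C; then LiCl, 2, rt
Reagents that add atoms: pivaloyl chloride, CC(C)(C)C(=O)Cl
Why: Pivaloyl chloride acylates the phenol and turns the acid into the mixed anhydride, which N-acylates the oxazolidinone under LiCl/Et3N activation (mixed-anhydride N-acylation), so phenol protection and auxiliary loading are one operation; no stereocenter is formed.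

**Step 2**
Reactants: 4 (S)-4-isopropyl-3-[3-(3-methoxy-4-pivaloyloxyphenyl)propanoyl]oxazolidin-2-one (two molecules)
Product: 6 (2R,3R)-2,3-bis(3-methoxy-4-pivaloyloxybenzyl)-1,4-bis[(S)-4-isopropyl-2-oxooxazolidin-3-yl]butane-1,4-dione, via lithium Z-enolate 5 (not isolated)
Conditions: LiN(iPr)2 (1.1 equiv), THF, −78 °C; then TiCl4 (1.1 equiv), −78 °C → rt
Reagents that add atoms: none
Why: Oxidative enolate homocoupling (the titanium enolate is oxidised by one electron, TiCl4 ending as TiCl3) forms the 8–8' bond, each new stereocenter being made on the enolate face anti to the isopropyl group as in an Evans alkylation, which gives the (R,R)-dimer; the hindered aryl pivalates tolerate the amide base at −78 °C.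

**Step 3**
Reactants: 6 (R,R)-bis-imide
Product: 7 (−)-secoisolariciresinol, (2R,3R)-2,3-bis(4-hydroxy-3-methoxybenzyl)butane-1,4-diol
Conditions: LiBH4 (8 equiv), THF, 0 °C → 40 °C; aq. NH4Cl
Reagents that add atoms: none
Why: LiBH4 reductively cleaves both N-acyl oxazolidinones to primary alcohols without touching the α-stereocenters and also reduces the two activated aryl pivalates, so the C2-symmetric tetrol is released in one reduction.

**Step 4**
Reactants: 7 (−)-secoisolariciresinol
Product: 11 (+)-pinoresinol (7S,8R,7'S,8'R), via seco quinone methide 8 (not isolated), via tetrahydrofuran intermediate 9 (not isolated), via quinone methide 10 (not isolated)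
Conditions: DDQ (2.05 equiv, two portions), 1,4-dioxane, 15 °C → rt, dark
Reagents that add atoms: none
Why: Proposed new method: DDQ abstracts hydride from a p-hydroxybenzylic CH2 to give the same p-quinone methide that the biosynthesis closes, the γ-hydroxyl of the other C6C3 unit adds 5-exo to form ring 1, and the second equivalent repeats this on ring B to close ring 2; C7 and C7' are set by the fixed C8/C8' centres, each aryl ending trans to the neighbouring ring-fusion bond (exo on the cis-fused bicycle); the closest known reaction type is the DDQ oxidative cyclisation of 4-alkylphenols carrying a pendant hydroxyl through p-quinone methides (intramolecular oxa-Michael addition).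

**Step 5**
Reactants: 11 (+)-pinoresinol; 12 (R)-4-benzyl-3-(2-chloroacetyl)oxazolidin-2-one
Product: 13 (+)-pinoresinol mono-4-O-[2-((R)-4-benzyl-2-oxooxazolidin-3-yl)-2-oxoethyl] ether
Conditions: 12 (0.9 equiv), K2CO3 (1.0 equiv), NaI (0.1 equiv), MeCN, rt; 11 recovered
Reagents that add atoms: none
Why: Williamson O-alkylation (SN2, Finkelstein-assisted) of one of the two homotopic phenols of C2-symmetric 11 gives a single mono-ether whichever phenol reacts, so the only loss is statistical (bis-ether and recovered 11); mild carbonate leaves the imide intact.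

**Step 6**
Reactants: 13 pinoresinol aryloxyacetyl imide; 14 4-benzyloxy-3-methoxybenzaldehyde (O-benzylvanillin)
Product: 16 (R)-4-benzyl-3-[(2R,3S)-3-(4-benzyloxy-3-methoxyphenyl)-3-hydroxy-2-(pinoresinol-4-O-yl)propanoyl]oxazolidin-2-one, via dibutylboron Z-enolate 15 (not isolated)
Conditions: Bu2BOTf (2.3 equiv), iPr2NEt (2.6 equiv), CH2Cl2, −78 → 0 °C; then 14, −78 → 0 °C; pH 7 buffer, MeOH, H2O2, 0 °C
Reagents that add atoms: none
Why: Evans syn-aldol: the boron Z-enolate of the aryloxyacetyl imide (the free phenol is masked in the flask as its borinate by the extra Bu2BOTf) adds to 14 through a Zimmerman–Traxler chair on the face away from the auxiliary benzyl group, which sets C8'' and C7'' together (2R,3S in the imide, syn, which is the threo series).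

**Step 7**
Reactants: 16 syn-aldol imide
Product: 19 ring C 4''-O-benzyl ether of the target, via pinoresinol-type diol 17 (not isolated), via ring B quinone methide 18 (not isolated)
Conditions: NaBH4 (4 equiv), 1,4-dioxane/H2O 3:1, 0 °C → rt; then 2 M aq. NaOH, NaBH4 (6 equiv), 90 °C, Ar; aq. NH4Cl
Reagents that add atoms: none
Why: Proposed new method: borohydride first cleaves the imide to the primary alcohol (known reductive auxiliary removal, giving the 7''S,8''S diol 17), then in hot alkali the ring B phenoxide expels the benzylic alkoxide (retro-oxa-Michael, the reverse of the ring closure) to give p-quinone methide 18, which borohydride traps irreversibly at C7'; the ring A side cannot open because its phenol is alkylated, ring C is protected as a benzyl ether so its benzylic alcohol cannot ionise, C7' becomes CH2 and C7, C8, C8' are untouched; the closest known reaction types are the NaBH4/aqueous NaOH reduction of p-hydroxybenzyl alcohols to p-alkylphenols through quinone methides and the enzymatic pinoresinol reductase step.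

**Step 8**
Reactants: 19 ring C benzyl ether
Product: 20 target
Conditions: H2 (1 atm), 10% Pd/C, EtOAc/EtOH, rt, stopped at full debenzylation
Reagents that add atoms: none
Why: Hydrogenolysis of the aryl benzyl ether is much faster than that of the cyclic dialkyl benzylic ether or of the benzylic alcohol under neutral conditions, so the reaction stops at the free phenol with no stereocenter affected.

**Compound list**
1 | 3-(4-hydroxy-3-methoxyphenyl)propanoic acid (dihydroferulic acid) | COc1cc(CCC(=O)O)ccc1O | starting material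
2 | (S)-4-isopropyloxazolidin-2-one | CC(C)[C@H]1COC(=O)N1 | starting material
3 | 3-(3-methoxy-4-pivaloyloxyphenyl)propanoic pivalic anhydride | COc1cc(CCC(=O)OC(=O)C(C)(C)C)ccc1OC(=O)C(C)(C)C | intermediate
4 | (S)-4-isopropyl-3-[3-(3-methoxy-4-pivaloyloxyphenyl)propanoyl]oxazolidin-2-one | COc1cc(CCC(=O)N2[C@@H](C(C)C)COC2=O)ccc1OC(=O)C(C)(C)C | intermediate
5 | lithium Z-enolate of 4 | COc1cc(C/C=C(\O[Li])N2[C@@H](C(C)C)COC2=O)ccc1OC(=O)C(C)(C)C | intermediate
6 | (2R,3R)-2,3-bis(3-methoxy-4-pivaloyloxybenzyl)-1,4-bis[(S)-4-isopropyl-2-oxooxazolidin-3-yl]butane-1,4-dione | CC(C)[C@H]1COC(=O)N1C(=O)[C@H](Cc1ccc(OC(=O)C(C)(C)C)c(OC)c1)[C@@H](Cc1ccc(OC(=O)C(C)(C)C)c(OC)c1)C(=O)N1[C@@H](C(C)C)COC1=O | intermediate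
7 | (−)-secoisolariciresinol, (2R,3R) | OC[C@H](Cc1ccc(O)c(OC)c1)[C@@H](Cc1ccc(O)c(OC)c1)CO | intermediate
8 | C7 p-quinone methide of 7 | OC[C@H](C=C1C=CC(=O)C(OC)=C1)[C@@H](Cc1ccc(O)c(OC)c1)CO | intermediate
9 | tetrahydrofuran intermediate (7S,8R,8'R) | COc1cc(C[C@H]2CO[C@H](c3ccc(O)c(OC)c3)[C@H]2CO)ccc1O | intermediate
10 | C7' p-quinone methide of 9 | COC1=CC(=C[C@H]2CO[C@H](c3ccc(O)c(OC)c3)[C@H]2CO)C=CC1=O | intermediate
11 | (+)-pinoresinol (7S,8R,7'S,8'R) | COc1cc([C@H]2OC[C@H]3[C@@H]2CO[C@@H]3c2ccc(O)c(OC)c2)ccc1O | intermediate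
12 | (R)-4-benzyl-3-(2-chloroacetyl)oxazolidin-2-one | O=C(CCl)N1[C@H](Cc2ccccc2)COC1=O | starting material
13 | (+)-pinoresinol mono-4-O-[2-((R)-4-benzyl-2-oxooxazolidin-3-yl)-2-oxoethyl] ether | COc1cc([C@H]2OC[C@H]3[C@@H]2CO[C@@H]3c2ccc(OCC(=O)N4[C@H](Cc5ccccc5)COC4=O)c(OC)c2)ccc1O | intermediate
14 | 4-benzyloxy-3-methoxybenzaldehyde (O-benzylvanillin) | COc1cc(C=O)ccc1OCc1ccccc1 | starting material
15 | dibutylboron Z-enolate of 13, ring B phenol as dibutylborinate | COc1cc([C@H]2OC[C@H]3[C@@H]2CO[C@@H]3c2ccc(O/C=C(\OB(CCCC)CCCC)N4[C@H](Cc5ccccc5)COC4=O)c(OC)c2)ccc1OB(CCCC)CCCC | intermediate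
16 | syn-aldol imide (2R,3S) on the pinoresinol core | COc1cc([C@H]2OC[C@H]3[C@@H]2CO[C@@H]3c2ccc(O[C@@H](C(=O)N4[C@H](Cc5ccccc5)COC4=O)[C@@H](O)c4ccc(OCc5ccccc5)c(OC)c4)c(OC)c2)ccc1O | intermediate
17 | (7''S,8''S)-4''-O-benzylguaiacylglycerol 8''-O-4 ether of (+)-pinoresinol | COc1cc([C@H]2OC[C@H]3[C@@H]2CO[C@@H]3c2ccc(O[C@@H](CO)[C@@H](O)c4ccc(OCc5ccccc5)c(OC)c4)c(OC)c2)ccc1O | intermediate
18 | ring B p-quinone methide formed by opening ring 2 of 17 | COC1=CC(=C[C@H]2CO[C@H](c3ccc(O[C@@H](CO)[C@@H](O)c4ccc(OCc5ccccc5)c(OC)c4)c(OC)c3)[C@H]2CO)C=CC1=O | intermediate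
19 | ring C 4''-O-benzyl ether of the target | COc1cc(C[C@H]2CO[C@H](c3ccc(O[C@@H](CO)[C@@H](O)c4ccc(OCc5ccccc5)c(OC)c4)c(OC)c3)[C@H]2CO)ccc1O | intermediate
20 | target | COc1cc(C[C@H]2CO[C@H](c3ccc(O[C@@H](CO)[C@@H](O)c4ccc(O)c(OC)c4)c(OC)c3)[C@H]2CO)ccc1O | target

**Totals**
Total step count: 8. Longest linear sequence: 8 steps (1 → 20).

**Steps most likely to fail**

Step 7 (selective reductive ring opening). The ring opening is reversible and the tethered alkoxide may re-close faster than hydride traps the quinone methide, so conversion may stall. The fallback sets out from 17, isolated after the room-temperature stage, and comes back at 19. DDQ (1.1 equiv) in wet dioxane oxidises the benzylic C–H of the free-phenolic benzylic ether, the phenol-selective counterpart of an oxidative p-methoxybenzyl ether cleavage. Water then opens ring 2 irreversibly to the 7'-oxo keto alcohol F6. NaBH4 at 0 °C reduces the ketone before C8' can epimerise, and NaBH4 in hot aqueous NaOH removes the resulting p-hydroxybenzylic hydroxyl through the quinone methide, which can no longer re-close, giving 19.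

Step 4 (twofold DDQ cyclisation). Risks are over-oxidation of the phenolic benzylic ethers formed and acid-promoted Friedel–Crafts closure to an aryltetralin. The fallback sets out from 7 and comes back at 20; it replaces the furofuran detour by protecting-group differentiation and a single oxidative cyclisation.
- BnBr (1 equiv) and K2CO3 give the mono-benzyl ether (2R,3R)-2-(4-benzyloxy-3-methoxybenzyl)-3-(4-hydroxy-3-methoxybenzyl)butane-1,4-diol F1; this is a single compound because 7 is C2-symmetric.
- One equivalent of DDQ cyclises only the free-phenol side to the 4'-O-benzyl ether F2.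
- Alkylation with 12 gives the ring A aryloxyacetyl imide F3.
- The Evans syn-aldol with 14 (extra Bu2BOTf for the 9-OH) gives the aldol imide F4.
- LiBH4 gives the ring B, ring C di-O-benzyl ether of the target F5, and hydrogenolysis gives 20.

This fallback also makes step 7 unnecessary.

Step 5 (mono-alkylation with a base-sensitive chloroacetyl imide). Phenoxide may attack the imide carbonyl instead of displacing chloride. The fallback sets out from 11 and comes back at 13 and forms the same ether under neutral redox-condensation conditions. (R)-4-Benzyloxazolidin-2-one is acylated with benzyloxyacetyl chloride to (R)-4-benzyl-3-(2-benzyloxyacetyl)oxazolidin-2-one F7. Hydrogenolysis gives (R)-4-benzyl-3-(2-hydroxyacetyl)oxazolidin-2-one F8. A Mitsunobu reaction of 11 with F8 (PPh3, DIAD, THF) then gives 13.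

**Further compounds**
F1 | step 4 | (2R,3R)-2-(4-benzyloxy-3-methoxybenzyl)-3-(4-hydroxy-3-methoxybenzyl)butane-1,4-diol | OC[C@H](Cc1ccc(O)c(OC)c1)[C@@H](Cc1ccc(OCc2ccccc2)c(OC)c1)CO
F2 | step 4 | 4'-O-benzyl ether of 9 (ring B benzylated) | COc1cc(C[C@H]2CO[C@H](c3ccc(O)c(OC)c3)[C@H]2CO)ccc1OCc1ccccc1
F3 | step 4 | ring A O-[2-((R)-4-benzyl-2-oxooxazolidin-3-yl)-2-oxoethyl] ether of F2 | COc1cc(C[C@H]2CO[C@H](c3ccc(OCC(=O)N4[C@H](Cc5ccccc5)COC4=O)c(OC)c3)[C@H]2CO)ccc1OCc1ccccc1
F4 | step 4 | syn-aldol imide (2R,3S) on the ring B benzylated core of 9 | COc1cc(C[C@H]2CO[C@H](c3ccc(O[C@@H](C(=O)N4[C@H](Cc5ccccc5)COC4=O)[C@@H](O)c4ccc(OCc5ccccc5)c(OC)c4)c(OC)c3)[C@H]2CO)ccc1OCc1ccccc1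
F5 | step 4 | ring B, ring C di-O-benzyl ether of the target | COc1cc(C[C@H]2CO[C@H](c3ccc(O[C@@H](CO)[C@@H](O)c4ccc(OCc5ccccc5)c(OC)c4)c(OC)c3)[C@H]2CO)ccc1OCc1ccccc1
F6 | step 7 | 7'-oxo keto alcohol from oxidative opening of ring 2 of 17 | COc1cc(C(=O)[C@H]2CO[C@H](c3ccc(O[C@@H](CO)[C@@H](O)c4ccc(OCc5ccccc5)c(OC)c4)c(OC)c3)[C@H]2CO)ccc1O
F7 | step 5 | (R)-4-benzyl-3-(2-benzyloxyacetyl)oxazolidin-2-one | O=C(COCc1ccccc1)N1[C@H](Cc2ccccc2)COC1=O
F8 | step 5 | (R)-4-benzyl-3-(2-hydroxyacetyl)oxazolidin-2-one | O=C(CO)N1[C@H](Cc2ccccc2)COC1=O
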